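**Retrosynthetic overview**

1. Locants follow 2,6-dioxabicyclo[3.3.0]octane: ring A = C1(Me)–O2–C3(=O)–C4–C5(H), ring B = C5–O6–C7(Me, chain)–C8H2–C1; target 12 is (1S,5S,7S). 12 ⇐ 11 by oxidation of the only ether CH2 (C3), so ring A is carried as an oxolane, one oxidation level below the lactone.
2. 11 ⇐ 9 (key step): formation of the C8–C1 bond closes ring B onto ring A in a Lewis-acid ketal/enol ether rearrangement (9 → 10), and AlMe3 then sets C7 in the same flask.
3. Enabling feature: in ring B the two fully substituted carbons C7 and C1 are both ketone-level carbons in a 1,3 (aldol) relation across C8H2, and O6 ties C7 to C5, the neighbour of C1. C7 can therefore be stored as an enol ether on the C5 oxygen and C1 as the methyl ketal carbon of ring A.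
4. 9 ⇐ ester 8 (Petasis methylenation) ⇐ acid 3 (from 1 + 2) + ketal alcohol 7 ⇐ (S)-α-hydroxy-γ-butyrolactone 4, the source of C5.
5. Ring order: ring A first (from 4, as cyclic ketal), ring B in the key step, lactone carbonyl last.

Key step: step 6

Remark on the chemistry: 3 is prepared rather than bought, since its commercial supply is uncertain; the C2 epimers of 6–9 and the C7 epimers of 10 are carried as mixtures because the key step erases these centres.

**Step 1**
Reactants: 1 11-bromoundecanoic acid; 2 phenethylmagnesium chloride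
Product: 3 13-phenyltridecanoic acid
Conditions: 2 (2.3 equiv), Li2CuCl4 (3 mol %), THF, −20 → 0 °C; then 1 M HCl
Reagents that add atoms: none
Why: Kochi-type copper-catalysed sp3–sp3 coupling of a primary alkyl bromide with a primary Grignard reagent should work here because the first equivalent of 2 turns the acid into its unreactive chloromagnesium carboxylate.

**Step 2**
Reactants: 4 (S)-3-hydroxyoxolan-2-one
Product: 5 (S)-3-(triethylsilyloxy)oxolan-2-one
Conditions: TESCl, imidazole, CH2Cl2, 0 °C → rt
Reagents that add atoms: chlorotriethylsilane, CC[Si](Cl)(CC)CC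
Why: Standard imidazole-promoted silylation of a secondary alcohol blocks the hydroxyl against MeLi and leaves the C3 stereocentre (future C5) untouched.

**Step 3**
Reactants: 5 (S)-3-(triethylsilyloxy)oxolan-2-one
Product: 7 (3S)-2-methoxy-2-methyloxolan-3-ol, via lactol 6 (not isolated)
Conditions: MeLi (1.05 equiv), THF, −78 °C; AcOH (1.1 equiv)/MeOH quench; then PPTS (0.1 equiv), MeOH, rt; Et3N before concentration
Reagents that add atoms: methyllithium, [Li]C; methanol, CO
Why: Mono-addition of MeLi to a γ-lactone at −78 °C should stop at the lithium hemiketal, and acidic methanol then converts lactol 6 into the cyclic methyl ketal (Fischer-type ketalisation) while methanolysing the TES ether, the stereocentre being a spectator.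

**Step 4**
Reactants: 7 (3S)-2-methoxy-2-methyloxolan-3-ol; 3 13-phenyltridecanoic acid
Product: 8 (3S)-2-methoxy-2-methyloxolan-3-yl 13-phenyltridecanoate
Conditions: DCC, DMAP (0.3 equiv), CH2Cl2, 0 °C → rt
Reagents that add atoms: none
Why: Steglich esterification should acylate the hindered secondary alcohol under conditions mild enough for the methyl ketal.

**Step 5**
Reactants: 8 (3S)-2-methoxy-2-methyloxolan-3-yl 13-phenyltridecanoate
Product: 9 (3S)-2-methoxy-2-methyl-3-[(14-phenyltetradec-1-en-2-yl)oxy]oxolane
Conditions: Cp2TiMe2 (2.5 equiv), toluene, 65 °C, dark; filtration through basic alumina (Et3N)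
Reagents that add atoms: dimethyltitanocene (Cp2TiMe2), C[Ti](C)(C1C=CC=C1)C1C=CC=C1
Why: Petasis methylenation converts the only carbonyl group into the regiodefined 1,1-disubstituted enol ether through Cp2Ti=CH2 cycloaddition/cycloreversion, with ketal, ether and arene inert to the reagent.

**Step 6**
Reactants: 9 (3S)-2-methoxy-2-methyl-3-[(14-phenyltetradec-1-en-2-yl)oxy]oxolane
Product: 11 (1S,5S,7S)-1,7-dimethyl-7-(12-phenyldodecyl)-2,6-dioxabicyclo[3.3.0]octane, via bicyclic methyl ketal 10 (not isolated)
Conditions: TMSOTf (0.15 equiv), 2,6-di-tert-butyl-4-methylpyridine (0.3 equiv), CH2Cl2 (0.01 M), −78 → −40 °C; then AlMe3 (4 equiv), −78 → 0 °C; aq. Rochelle salt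
Reagents that add atoms: trimethylaluminium, C[Al](C)C
Why: Proposed new method: TMSOTf should ionise the ring-A methyl ketal (Me3SiOMe leaves) to a 2-methyloxolan-2-ylium ion, whose cationic carbon (future C1) is attacked by the terminal CH2 (future C8) of the enol ether held on the neighbouring oxygen, giving the C8–C1 bond and a ring-B oxocarbenium ion at C7 that Me3SiOMe caps as ketal 10 with return of TMSOTf; AlMe3 then re-ionises 10 and transfers methyl to C7. The closest known reaction types are the Petasis–Ferrier rearrangement of 4-methylene-1,3-dioxolanes to oxolan-3-ones (recombination of an O-tethered enol and an oxocarbenium ion to a five-membered ring), Mukaiyama-type additions of 2-alkoxyalkenes to ketal-derived oxocarbenium ions, and AlMe3 methylation of cyclic ketals to tertiary ethers; what is new is the placement of the enol ether on the oxygen next to the cationic carbon, so that a C–C bond closes the ring. Ring B closes in a 5-(enolendo)-exo-trig mode, formally disfavoured but the same mode as in the Petasis–Ferrier oxolane synthesis and in cyclopentenone formation from 1,4-diketones. C1 is controlled by C5: the three-atom O6–C7=C8 tether reaches the cation only on the face of the C5–O6 bond, so only the cis-fused bicycle can form; C7 is controlled by the bicyclic oxocarbenium ion, which should take methyl by inside attack on the envelope with O2 pseudoaxial and the C1 methyl pseudoequatorial, i.e. syn to O2 (1,3-cis to alkoxy, 1,3-trans to alkyl), possibly helped by O2–Al coordination. The step needs ketal ionisation to win over protonation of the enol ether, and C–C closure to win over oligomerisation and over proton loss from the CH next to the cation (which would erase the stereocentre); aprotic conditions with a hindered pyridine, low temperature, high dilution and the proximity of the regiodefined enol ether should secure this.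

**Step 7**
Reactants: 11 (1S,5S,7S)-1,7-dimethyl-7-(12-phenyldodecyl)-2,6-dioxabicyclo[3.3.0]octane
Product: 12 plakortone L, (1S,5S,7S)-1,7-dimethyl-7-(12-phenyldodecyl)-2,6-dioxabicyclo[3.3.0]octan-3-one
Conditions: RuCl3·xH2O (5 mol %), NaIO4 (3 equiv), EtOAc/MeCN/H2O, 0 °C → rt, stopped at full conversion of 11
Reagents that add atoms: sodium periodate, [Na+].[O-]I(=O)(=O)=O
Why: RuO4-catalysed oxidation of a cyclic ether to a γ-lactone should attack the only ether methylene (C3), since C1 and C7 are quaternary and C5–H is a hindered bridgehead methine, and no stereocentre is affected.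

**Compound list**

1 | 11-bromoundecanoic acid | OC(=O)CCCCCCCCCCBr | starting material
2 | phenethylmagnesium chloride | Cl[Mg]CCc1ccccc1 | starting material
3 | 13-phenyltridecanoic acid | OC(=O)CCCCCCCCCCCCc1ccccc1 | intermediate
4 | (S)-3-hydroxyoxolan-2-one ((S)-α-hydroxy-γ-butyrolactone) | O[C@H]1CCOC1=O | starting material
5 | (S)-3-(triethylsilyloxy)oxolan-2-one | CC[Si](CC)(CC)O[C@H]1CCOC1=O | intermediate
6 | (3S)-2-methyl-3-(triethylsilyloxy)oxolan-2-ol (lactol, C2 epimers, in equilibrium with the open hydroxy ketone) | CC[Si](CC)(CC)O[C@H]1CCOC1(C)O | intermediate (not isolated)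
7 | (3S)-2-methoxy-2-methyloxolan-3-ol (C2 epimers) | O[C@H]1CCOC1(C)OC | intermediate
8 | (3S)-2-methoxy-2-methyloxolan-3-yl 13-phenyltridecanoate | O=C(CCCCCCCCCCCCc1ccccc1)O[C@H]1CCOC1(C)OC | intermediate
9 | (3S)-2-methoxy-2-methyl-3-[(14-phenyltetradec-1-en-2-yl)oxy]oxolane | C=C(CCCCCCCCCCCCc1ccccc1)O[C@H]1CCOC1(C)OC | intermediate
10 | (1S,5S)-7-methoxy-1-methyl-7-(12-phenyldodecyl)-2,6-dioxabicyclo[3.3.0]octane (C7 epimers) | COC1(CCCCCCCCCCCCc2ccccc2)C[C@]2(C)OCC[C@@H]2O1 | intermediate (not isolated)
11 | (1S,5S,7S)-1,7-dimethyl-7-(12-phenyldodecyl)-2,6-dioxabicyclo[3.3.0]octane | C[C@]1(CCCCCCCCCCCCc2ccccc2)C[C@]2(C)OCC[C@@H]2O1 | intermediate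
12 | plakortone L, (1S,5S,7S)-1,7-dimethyl-7-(12-phenyldodecyl)-2,6-dioxabicyclo[3.3.0]octan-3-one | C[C@]1(CCCCCCCCCCCCc2ccccc2)C[C@]2(C)OC(=O)C[C@@H]2O1 | target

**Step count and risks**

Total step count: 7. Longest linear sequence: 6 steps (steps 2–7, from 4).

Steps most likely to fail:

1. Step 6 (proposed new method). The C–C closure may be outrun by proton loss from the oxolanylium ion (erasing the stereocentre), by intermolecular ketal/enol ether oligomerisation or by protic isomerisation of the enol ether, and methyl delivery may show poor facial selectivity. The fallback uses known chemistry, sets out from 3 and 7 and returns at 11. Acid 3 with MeLi (2.2 equiv, THF, 0 °C) should give 14-phenyltetradecan-2-one F1, and LDA/TMSCl (THF, −78 °C) its kinetic trimethylsilyl enol ether F2. Alcohol 7 is silylated (TMSCl, Et3N) to the trimethylsilyl ether F3. TMSOTf-mediated Mukaiyama-type substitution of ketal F3 by F2 (CH2Cl2, −78 °C) should give the oxolanyl ketone F4, the new bond forming cis to the neighbouring silyloxy group. Mild desilylation (PPTS, wet THF) lets the freed hydroxyl close onto the ketone as the bicyclic hemiketal F5; only the cis isomer can close. AlMe3/TMSOTf (CH2Cl2, −78 → 0 °C) then methylates C7 to give 11. Here the C8–C1 bond is made between two molecules and ring B is closed by hemiketal formation.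

2. Step 7. Oxidative degradation of the phenyl ring by RuO4, or over-oxidation at the C5 methine, may compete with oxidation of the ether CH2. The fallback moves the oxidation to a stage without arene, sets out from 7 and returns at 12. Silylation (TBSCl, imidazole) gives the silyl ether F6. Buffered RuCl3·xH2O/NaIO4 oxidation of its ether CH2 should give the lactone pseudo-ester F7. Lewis-acid substitution of the methoxy group of F7 (TMSOTf or BF3·OEt2, CH2Cl2, −78 °C) by the silyl enol ether F2 of the first fallback should give the keto lactone F8. HF·pyridine removes the silyl group and gives the hemiketal lactone F9. AlMe3/TMSOTf (−78 → −20 °C) then methylates C7 to give 12.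

3. Step 5. Methylenation of the hindered ester may be incomplete, and the acid-labile enol ether may hydrolyse or isomerise during isolation. The fallback forms the enol ether by C–O bond formation and elimination, sets out from 7 and 2 and returns at 9. Kochi coupling of 2 with commercial 12-bromododec-1-ene (Li2CuCl4, THF) should give 14-phenyltetradec-1-ene F10. NIS-mediated alkoxyiodination of F10 (excess) with 7 (CH2Cl2, −20 °C → rt) should give the Markovnikov β-iodo ether F11. t-BuOK (THF, 0 °C) then eliminates HI to give 9.

**Further compounds**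

F1 | step 6 | 14-phenyltetradecan-2-one | CC(=O)CCCCCCCCCCCCc1ccccc1
F2 | step 6 | trimethyl[(14-phenyltetradec-1-en-2-yl)oxy]silane | C=C(CCCCCCCCCCCCc1ccccc1)O[Si](C)(C)C
F3 | step 6 | {[(3S)-2-methoxy-2-methyloxolan-3-yl]oxy}trimethylsilane | C[Si](C)(C)O[C@H]1CCOC1(C)OC
F4 | step 6 | 1-[(2S,3S)-2-methyl-3-(trimethylsilyloxy)oxolan-2-yl]-14-phenyltetradecan-2-one | O=C(CCCCCCCCCCCCc1ccccc1)C[C@]1(C)OCC[C@@H]1O[Si](C)(C)C
F5 | step 6 | (1S,5S)-1-methyl-7-(12-phenyldodecyl)-2,6-dioxabicyclo[3.3.0]octan-7-ol | OC1(CCCCCCCCCCCCc2ccccc2)C[C@]2(C)OCC[C@@H]2O1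
F6 | step 7 | tert-butyl{[(3S)-2-methoxy-2-methyloxolan-3-yl]oxy}dimethylsilane | CC(C)(C)[Si](C)(C)O[C@H]1CCOC1(C)OC
F7 | step 7 | (4S)-4-[(tert-butyldimethylsilyl)oxy]-5-methoxy-5-methyloxolan-2-one | CC(C)(C)[Si](C)(C)O[C@H]1CC(=O)OC1(C)OC
F8 | step 7 | (4S,5S)-4-[(tert-butyldimethylsilyl)oxy]-5-methyl-5-(2-oxo-14-phenyltetradecyl)oxolan-2-one | O=C(CCCCCCCCCCCCc1ccccc1)C[C@]1(C)OC(=O)C[C@@H]1O[Si](C)(C)C(C)(C)C
F9 | step 7 | (1S,5S)-7-hydroxy-1-methyl-7-(12-phenyldodecyl)-2,6-dioxabicyclo[3.3.0]octan-3-one | OC1(CCCCCCCCCCCCc2ccccc2)C[C@]2(C)OC(=O)C[C@@H]2O1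
F10 | step 5 | 14-phenyltetradec-1-ene | C=CCCCCCCCCCCCCc1ccccc1
F11 | step 5 | (3S)-3-[(1-iodo-14-phenyltetradecan-2-yl)oxy]-2-methoxy-2-methyloxolane | ICC(CCCCCCCCCCCCc1ccccc1)O[C@H]1CCOC1(C)OC
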